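The seven-membered ring (C1, C5–C10) has the C10 oxygen next to quaternary C1 and the C8(CH3)=C9 alkene. This is the pattern obtained when one methylene (C9) is spliced between the carbonyl carbon and the methyl-bearing α-carbon of a six-membered ketone. The route therefore builds a trans-fused hydrindan-10-one and inserts C9 in one telescoped operation: cyclopropanation of its C8=C10 trimethylsilyl enol ether, iron-mediated cleavage of the shared C8–C10 bond, and loss of HCl to give the C8=C9–C10 enone. The precursor is that enol ether with C6–OTBS and C4–OTES, made from a cyclopentenone by asymmetric conjugate methylation, aldol addition, isopropyl addition and ring-closing metathesis.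

Key step: step 12

Numbering and faces: core carbons keep the target's labels in every intermediate (C1 quaternary methyl carbon, C2 and C3 ring CH2, C4 carbinol carbon with isopropyl, C5 ring-fusion CH, C6 anisoyloxy carbon, C7 CH2, C8 methyl-bearing alkene carbon, C9 alkene CH, C10 acetoxy carbon); α is the face of H5, β the face of the C1 methyl.

Assumption: the sense of induction of the copper–phosphoramidite catalyst in step 3 is assigned on the derived ketone, and the ligand antipode giving (S)-configured C1 is used.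

Step 1
Reactants: 1 3-ethoxycyclopent-2-en-1-one; 2 1,3-dithiane
Product: 5 3-(1,3-dithian-2-yl)cyclopent-2-en-1-one, via 2-lithio-1,3-dithiane 3 (not isolated), via lithium alkoxide 1,2-adduct 4 (not isolated)
Conditions: n-BuLi, THF, −30 °C; then 1, −78 → 0 °C; then 1 M HCl (aq), rt
Reagents that add atoms: water, O
Why: Stork–Danheiser sequence in which the lithiated dithiane adds 1,2 to the vinylogous ester and aqueous acid converts the adduct into the 3-substituted enone with loss of ethanol, no stereocentre being formed.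

Step 2
Reactants: 5 3-(1,3-dithian-2-yl)cyclopent-2-en-1-one
Product: 6 3-(dimethoxymethyl)cyclopent-2-en-1-one
Conditions: PhI(OCOCF3)2, MeOH, 0 °C → rt
Reagents that add atoms: methanol, CO
Why: Oxidative dethioacetalisation by the hypervalent iodine reagent in methanol should give the dimethyl acetal directly, so that the reactive ene-aldehyde is never free and sulfur is removed before the copper-catalysed step.

Step 3
Reactants: 6 3-(dimethoxymethyl)cyclopent-2-en-1-one
Product: 8 (3S)-3-(dimethoxymethyl)-3-methylcyclopent-1-en-1-yl acetate, via aluminium enolate 7 (not isolated)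
Conditions: Me3Al, Cu(O2C-2-thienyl) (monovalent copper, 5 mol %), chiral phosphoramidite ligand (10 mol %), Et2O, −30 °C; then Ac2O, −30 → 0 °C
Reagents that add atoms: trimethylaluminium, C[Al](C)C; acetic anhydride, CC(=O)OC(C)=O
Why: Copper-catalysed asymmetric conjugate addition of Me3Al to a 3-substituted cyclopentenone should create quaternary C1 with the face chosen by the chiral phosphoramidite–copper complex, and O-acetylation of the aluminium enolate stores the C4=C5 enolate regiochemistry.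

Step 4
Reactants: 8 (3S)-3-(dimethoxymethyl)-3-methylcyclopent-1-en-1-yl acetate; 9 acrolein
Product: 11 (2S,3S)-3-(dimethoxymethyl)-2-[(1S)-1-hydroxyprop-2-en-1-yl]-3-methylcyclopentan-1-one, via lithium enolate 10 (not isolated)
Conditions: MeLi (2 equiv), THF, 0 °C; then 9, −78 °C; aq NH4Cl, −78 °C
Reagents that add atoms: none
Why: Regiospecific release of the lithium enolate from the enol acetate followed by a kinetic aldol addition through a Zimmerman–Traxler chair, in which the aldehyde should reach C5 on the face opposite the branched dimethoxymethyl group of C1 (C6 cis to the C1 methyl, the later trans ring fusion) and the (E)-enolate should favour the anti (6S) carbinol.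

Step 5
Reactants: 11 (2S,3S)-3-(dimethoxymethyl)-2-[(1S)-1-hydroxyprop-2-en-1-yl]-3-methylcyclopentan-1-one
Product: 12 (2S,3S)-2-[(1S)-1-(tert-butyldimethylsilyloxy)prop-2-en-1-yl]-3-(dimethoxymethyl)-3-methylcyclopentan-1-one
Conditions: TBSOTf, 2,6-lutidine, CH2Cl2, −78 °C
Reagents that add atoms: tert-butyldimethylsilyl triflate, CC(C)(C)[Si](C)(C)OS(=O)(=O)C(F)(F)F
Why: Low-temperature silylation of the aldol hydroxyl with a silyl triflate blocks retro-aldol and elimination pathways while the acetal, which needs higher temperature to be activated, is left alone.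

Step 6
Reactants: 12 (2S,3S)-2-[(1S)-1-(tert-butyldimethylsilyloxy)prop-2-en-1-yl]-3-(dimethoxymethyl)-3-methylcyclopentan-1-one
Product: 13 (1R,2S,3S)-2-[(1S)-1-(tert-butyldimethylsilyloxy)prop-2-en-1-yl]-3-(dimethoxymethyl)-3-methyl-1-(propan-2-yl)cyclopentan-1-ol
Conditions: i-PrMgCl, LaCl3·2LiCl, THF, −20 → 0 °C
Reagents that add atoms: isopropylmagnesium chloride, CC(C)[Mg]Cl
Why: Grignard addition promoted by LaCl3·2LiCl (which suppresses enolisation and β-hydride reduction) should occur on the α face of the C4 ketone, opposite the adjacent C5 side chain and the C1 methyl, giving (4R) with the hydroxyl cis to the C1 methyl.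

Step 7
Reactants: 13 (1R,2S,3S)-2-[(1S)-1-(tert-butyldimethylsilyloxy)prop-2-en-1-yl]-3-(dimethoxymethyl)-3-methyl-1-(propan-2-yl)cyclopentan-1-ol
Product: 15 (1S,2S,3R)-2-[(1S)-1-(tert-butyldimethylsilyloxy)prop-2-en-1-yl]-1-methyl-3-(propan-2-yl)-3-(triethylsilyloxy)cyclopentane-1-carbaldehyde, via collidinium N,O-acetal triflate 14 (not isolated)
Conditions: TESOTf (excess), 2,4,6-collidine, CH2Cl2, 0 °C → rt; then H2O
Reagents that add atoms: triethylsilyl triflate, CC[Si](CC)(CC)OS(=O)(=O)C(F)(F)F; water, O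
Why: The silyl triflate–collidine pair silylates the tertiary hydroxyl and, by the known chemoselective cleavage of aldehyde-derived acetals, turns the dimethyl acetal into a pyridinium N,O-acetal that water hydrolyses to the non-enolisable C10 aldehyde, so protection and unmasking share one operation and the TBS ether is untouched.

Step 8
Reactants: 15 (1S,2S,3R)-2-[(1S)-1-(tert-butyldimethylsilyloxy)prop-2-en-1-yl]-1-methyl-3-(propan-2-yl)-3-(triethylsilyloxy)cyclopentane-1-carbaldehyde
Product: 16 1-[(1S,2S,3R)-2-[(1S)-1-(tert-butyldimethylsilyloxy)prop-2-en-1-yl]-1-methyl-3-(propan-2-yl)-3-(triethylsilyloxy)cyclopentyl]-2-methylprop-2-en-1-ol (both C10 epimers)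
Conditions: CH2=C(CH3)MgBr, THF, −78 → 0 °C
Reagents that add atoms: isopropenylmagnesium bromide, CC(=C)[Mg]Br
Why: Grignard 1,2-addition to the neopentyl aldehyde brings in C8 with its methyl group, and the configuration of the new C10 carbinol is irrelevant because C10 is oxidised in step 10.

Step 9
Reactants: 16 1-[(1S,2S,3R)-2-[(1S)-1-(tert-butyldimethylsilyloxy)prop-2-en-1-yl]-1-methyl-3-(propan-2-yl)-3-(triethylsilyloxy)cyclopentyl]-2-methylprop-2-en-1-ol
Product: 17 (3R,3aS,4S,7aS)-4-(tert-butyldimethylsilyloxy)-6,7a-dimethyl-3-(propan-2-yl)-3-(triethylsilyloxy)-2,3,3a,4,7,7a-hexahydro-1H-inden-7-ol (both C10 epimers)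
Conditions: second-generation Grubbs catalyst (5 mol %), CH2Cl2, 40 °C
Reagents that add atoms: none
Why: Ring-closing olefin metathesis between the monosubstituted C7 alkene and the 1,1-disubstituted C8 alkene should close the six-membered ring as a trisubstituted cyclohexene, the trans ring fusion being already fixed by C1 and C5.

Step 10
Reactants: 17 (3R,3aS,4S,7aS)-4-(tert-butyldimethylsilyloxy)-6,7a-dimethyl-3-(propan-2-yl)-3-(triethylsilyloxy)-2,3,3a,4,7,7a-hexahydro-1H-inden-7-ol
Product: 18 (3R,3aS,4S,7aS)-4-(tert-butyldimethylsilyloxy)-6,7a-dimethyl-3-(propan-2-yl)-3-(triethylsilyloxy)-1,2,3,3a,4,7a-hexahydro-7H-inden-7-one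
Conditions: Dess–Martin periodinane, NaHCO3, CH2Cl2, rt
Reagents that add atoms: none
Why: Dess–Martin oxidation of the secondary allylic alcohol converges both C10 epimers on the conjugated C7=C8–C10 enone under buffered conditions that touch neither silyl ether.

Step 11
Reactants: 18 (3R,3aS,4S,7aS)-4-(tert-butyldimethylsilyloxy)-6,7a-dimethyl-3-(propan-2-yl)-3-(triethylsilyloxy)-1,2,3,3a,4,7a-hexahydro-7H-inden-7-one
Product: 20 (3R,3aS,4S,7aS)-4-(tert-butyldimethylsilyloxy)-6,7a-dimethyl-3-(propan-2-yl)-3-(triethylsilyloxy)-7-(trimethylsilyloxy)-2,3,3a,4,5,7a-hexahydro-1H-indene, via lithium enolate 19 (not isolated)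
Conditions: LiBH(s-Bu)3, THF, −78 °C; then Me3SiCl, Et3N, −78 → 0 °C
Reagents that add atoms: chlorotrimethylsilane, C[Si](C)(C)Cl
Why: Conjugate hydride reduction of the cyclohexenone, which has no extra β-substituent and whose carbonyl is shielded by quaternary C1, should give the C8=C10 enolate regiospecifically, and O-silylation then gives the tetrasubstituted silyl enol ether without forcing enolisation of a hindered ketone.

Step 12
Reactants: 20 (3R,3aS,4S,7aS)-4-(tert-butyldimethylsilyloxy)-6,7a-dimethyl-3-(propan-2-yl)-3-(triethylsilyloxy)-7-(trimethylsilyloxy)-2,3,3a,4,5,7a-hexahydro-1H-indene; 21 diiodomethane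
Product: 24 (1R,3aS,8S,8aS)-8-(tert-butyldimethylsilyloxy)-3a,6-dimethyl-1-(propan-2-yl)-1-(triethylsilyloxy)-2,3,3a,7,8,8a-hexahydroazulen-4(1H)-one, via siloxycyclopropane 22 (not isolated), via β-chloro ketone 23 (not isolated)
Conditions: Et2Zn, CH2I2 (21), CH2Cl2, 0 °C → rt; then FeCl3, DMF, 0 °C → rt; then NaOAc, MeOH, reflux
Reagents that add atoms: none
Why: The zinc carbenoid (Simmons–Smith reaction under Furukawa conditions) should transfer CH2 to the electron-rich C8=C10 enol ether, so that C9 is bonded to both C8 and C10 in a siloxybicyclo[4.1.0]heptane. Trivalent iron then oxidises the siloxycyclopropane (the known FeCl3 ring enlargement of siloxybicycloalkanes) to an oxygen-centred radical at C10, β-scission breaks the shared C8–C10 bond to leave a tertiary C8 radical in the enlarged ring, chlorine transfer from FeCl3 gives the β-chloro ketone, and acetate removes HCl through the C9 enolate to give the conjugated C8=C9–C10 enone. The seven-membered ring is thus not closed by a cyclisation but arises by [2+1] methylene transfer followed by fragmentation of the bond common to the three- and six-membered rings. No stereocentre is created, because C8 and C10 both end trigonal and C1, C4, C5 and C6 are not touched. The regiocontrol needed comes from the substrate: the ketone can enolise only towards C8 since C1 is quaternary, and the C8 methyl makes cleavage of the internal bond (tertiary radical) far easier than cleavage of the C9–C10 bond (primary radical). The hindered TES and TBS ethers should survive FeCl3 in DMF, whereas the trimethylsilyl group on the cyclopropanol oxygen is the one that is lost.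

Step 13
Reactants: 24 (1R,3aS,8S,8aS)-8-(tert-butyldimethylsilyloxy)-3a,6-dimethyl-1-(propan-2-yl)-1-(triethylsilyloxy)-2,3,3a,7,8,8a-hexahydroazulen-4(1H)-one
Product: 25 (1R,3aS,4S,8S,8aS)-8-(tert-butyldimethylsilyloxy)-3a,6-dimethyl-1-(propan-2-yl)-1-(triethylsilyloxy)-1,2,3,3a,4,7,8,8a-octahydroazulen-4-ol
Conditions: NaBH4, CeCl3·7H2O, MeOH, −40 → 0 °C
Reagents that add atoms: none
Why: Luche 1,2-reduction in which hydride should attack C10 from the α face, anti to the axial C1 methyl on the neighbouring quaternary carbon, giving the 10β (10S) allylic alcohol.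

Step 14
Reactants: 25 (1R,3aS,4S,8S,8aS)-8-(tert-butyldimethylsilyloxy)-3a,6-dimethyl-1-(propan-2-yl)-1-(triethylsilyloxy)-1,2,3,3a,4,7,8,8a-octahydroazulen-4-ol
Product: 26 (1R,3aS,4R,8S,8aS)-8-(tert-butyldimethylsilyloxy)-3a,6-dimethyl-1-(propan-2-yl)-1-(triethylsilyloxy)-1,2,3,3a,4,7,8,8a-octahydroazulen-4-yl acetate
Conditions: PPh3, DIAD, AcOH, toluene/THF, 0 °C → rt
Reagents that add atoms: acetic acid, CC(=O)O
Why: Mitsunobu esterification with acetic acid displaces the activated allylic hydroxyl with inversion from the open α face and so installs the 10α (10R) acetate in one step, SN2′ attack being disfavoured because C8 is fully substituted.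

Step 15
Reactants: 26 (1R,3aS,4R,8S,8aS)-8-(tert-butyldimethylsilyloxy)-3a,6-dimethyl-1-(propan-2-yl)-1-(triethylsilyloxy)-1,2,3,3a,4,7,8,8a-octahydroazulen-4-yl acetate
Product: 27 (1R,3aS,4R,8S,8aS)-1,8-dihydroxy-3a,6-dimethyl-1-(propan-2-yl)-1,2,3,3a,4,7,8,8a-octahydroazulen-4-yl acetate
Conditions: HF·pyridine, pyridine, THF, 0 °C → rt
Reagents that add atoms: none
Why: Fluoride-mediated cleavage of both silyl ethers under buffered, weakly acidic conditions should leave the allylic acetate in place and avoid the base-induced acyl migration that fluoride salts could cause.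

Step 16
Reactants: 27 (1R,3aS,4R,8S,8aS)-1,8-dihydroxy-3a,6-dimethyl-1-(propan-2-yl)-1,2,3,3a,4,7,8,8a-octahydroazulen-4-yl acetate; 28 4-methoxybenzoyl chloride
Product: 29 (1R,3aS,4R,8S,8aS)-4-acetoxy-1-hydroxy-3a,6-dimethyl-1-(propan-2-yl)-1,2,3,3a,4,7,8,8a-octahydroazulen-8-yl 4-methoxybenzoate (CNP0256979.2)
Conditions: 28, Et3N, DMAP (cat.), CH2Cl2, 0 °C → rt
Reagents that add atoms: none
Why: DMAP-catalysed acylation should discriminate the secondary C6 hydroxyl from the hindered tertiary C4 hydroxyl and so complete the target without further protection.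

Compound list
1 | 3-ethoxycyclopent-2-en-1-one | CCOC1=CC(=O)CC1 | starting material
2 | 1,3-dithiane | C1CSCSC1 | starting material
3 | 2-lithio-1,3-dithiane | [Li]C1SCCCS1 | intermediate
4 | lithium 1-(1,3-dithian-2-yl)-3-ethoxycyclopent-2-en-1-olate (racemic) | CCOC1=CC(O[Li])(C2SCCCS2)CC1 | intermediate
5 | 3-(1,3-dithian-2-yl)cyclopent-2-en-1-one | O=C1C=C(C2SCCCS2)CC1 | intermediate
6 | 3-(dimethoxymethyl)cyclopent-2-en-1-one | COC(OC)C1=CC(=O)CC1 | intermediate
7 | dimethylaluminium (3S)-3-(dimethoxymethyl)-3-methylcyclopent-1-en-1-olate | COC(OC)[C@@]1(C)CCC(O[Al](C)C)=C1 | intermediate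
8 | (3S)-3-(dimethoxymethyl)-3-methylcyclopent-1-en-1-yl acetate | COC(OC)[C@@]1(C)CCC(OC(C)=O)=C1 | intermediate
9 | acrolein (prop-2-enal) | C=CC=O | starting material
10 | lithium (3S)-3-(dimethoxymethyl)-3-methylcyclopent-1-en-1-olate | COC(OC)[C@@]1(C)CCC(O[Li])=C1 | intermediate
11 | (2S,3S)-3-(dimethoxymethyl)-2-[(1S)-1-hydroxyprop-2-en-1-yl]-3-methylcyclopentan-1-one | COC(OC)[C@@]1(C)CCC(=O)[C@@H]1[C@@H](O)C=C | intermediate
12 | (2S,3S)-2-[(1S)-1-(tert-butyldimethylsilyloxy)prop-2-en-1-yl]-3-(dimethoxymethyl)-3-methylcyclopentan-1-one | COC(OC)[C@@]1(C)CCC(=O)[C@@H]1[C@@H](O[Si](C)(C)C(C)(C)C)C=C | intermediate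
13 | (1R,2S,3S)-2-[(1S)-1-(tert-butyldimethylsilyloxy)prop-2-en-1-yl]-3-(dimethoxymethyl)-3-methyl-1-(propan-2-yl)cyclopentan-1-ol | COC(OC)[C@@]1(C)CC[C@@](O)(C(C)C)[C@@H]1[C@@H](O[Si](C)(C)C(C)(C)C)C=C | intermediate
14 | 1-{methoxy[(1S,2S,3R)-2-[(1S)-1-(tert-butyldimethylsilyloxy)prop-2-en-1-yl]-1-methyl-3-(propan-2-yl)-3-(triethylsilyloxy)cyclopentyl]methyl}-2,4,6-trimethylpyridinium triflate (both C10 epimers) | COC([n+]2c(C)cc(C)cc2C)[C@@]1(C)CC[C@@](O[Si](CC)(CC)CC)(C(C)C)[C@@H]1[C@@H](O[Si](C)(C)C(C)(C)C)C=C.[O-]S(=O)(=O)C(F)(F)F | intermediate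
15 | (1S,2S,3R)-2-[(1S)-1-(tert-butyldimethylsilyloxy)prop-2-en-1-yl]-1-methyl-3-(propan-2-yl)-3-(triethylsilyloxy)cyclopentane-1-carbaldehyde | O=C[C@@]1(C)CC[C@@](O[Si](CC)(CC)CC)(C(C)C)[C@@H]1[C@@H](O[Si](C)(C)C(C)(C)C)C=C | intermediate
16 | 1-[(1S,2S,3R)-2-[(1S)-1-(tert-butyldimethylsilyloxy)prop-2-en-1-yl]-1-methyl-3-(propan-2-yl)-3-(triethylsilyloxy)cyclopentyl]-2-methylprop-2-en-1-ol (both C10 epimers) | C=C(C)C(O)[C@@]1(C)CC[C@@](O[Si](CC)(CC)CC)(C(C)C)[C@@H]1[C@@H](O[Si](C)(C)C(C)(C)C)C=C | intermediate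
17 | (3R,3aS,4S,7aS)-4-(tert-butyldimethylsilyloxy)-6,7a-dimethyl-3-(propan-2-yl)-3-(triethylsilyloxy)-2,3,3a,4,7,7a-hexahydro-1H-inden-7-ol (both C10 epimers, trans-fused) | CC(C)(C)[Si](C)(C)O[C@H]1C=C(C)C(O)[C@@]2(C)CC[C@@](O[Si](CC)(CC)CC)(C(C)C)[C@H]12 | intermediate
18 | (3R,3aS,4S,7aS)-4-(tert-butyldimethylsilyloxy)-6,7a-dimethyl-3-(propan-2-yl)-3-(triethylsilyloxy)-1,2,3,3a,4,7a-hexahydro-7H-inden-7-one | CC(C)(C)[Si](C)(C)O[C@H]1C=C(C)C(=O)[C@@]2(C)CC[C@@](O[Si](CC)(CC)CC)(C(C)C)[C@H]12 | intermediate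
19 | lithium (3R,3aS,4S,7aS)-4-(tert-butyldimethylsilyloxy)-6,7a-dimethyl-3-(propan-2-yl)-3-(triethylsilyloxy)-2,3,3a,4,5,7a-hexahydro-1H-inden-7-olate | CC(C)(C)[Si](C)(C)O[C@H]1CC(C)=C(O[Li])[C@@]2(C)CC[C@@](O[Si](CC)(CC)CC)(C(C)C)[C@H]12 | intermediate
20 | (3R,3aS,4S,7aS)-4-(tert-butyldimethylsilyloxy)-6,7a-dimethyl-3-(propan-2-yl)-3-(triethylsilyloxy)-7-(trimethylsilyloxy)-2,3,3a,4,5,7a-hexahydro-1H-indene (key-step precursor) | CC(C)(C)[Si](C)(C)O[C@H]1CC(C)=C(O[Si](C)(C)C)[C@@]2(C)CC[C@@](O[Si](CC)(CC)CC)(C(C)C)[C@H]12 | intermediate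
21 | diiodomethane | ICI | starting material
22 | siloxycyclopropane: 20 with a CH2 group (C9) bridging C8 and C10 (configuration of the two cyclopropane carbons not assigned) | CC(C)(C)[Si](C)(C)O[C@H]1CC2(C)CC2(O[Si](C)(C)C)[C@@]3(C)CC[C@@](O[Si](CC)(CC)CC)(C(C)C)[C@H]13 | intermediate
23 | (1R,3aS,8S,8aS)-8-(tert-butyldimethylsilyloxy)-6-chloro-3a,6-dimethyl-1-(propan-2-yl)-1-(triethylsilyloxy)-2,3,3a,5,6,7,8,8a-octahydroazulen-4(1H)-one (both C8 epimers) | CC(C)(C)[Si](C)(C)O[C@H]1CC(C)(Cl)CC(=O)[C@@]2(C)CC[C@@](O[Si](CC)(CC)CC)(C(C)C)[C@H]12 | intermediate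
24 | (1R,3aS,8S,8aS)-8-(tert-butyldimethylsilyloxy)-3a,6-dimethyl-1-(propan-2-yl)-1-(triethylsilyloxy)-2,3,3a,7,8,8a-hexahydroazulen-4(1H)-one (key-step product) | CC(C)(C)[Si](C)(C)O[C@H]1CC(C)=CC(=O)[C@@]2(C)CC[C@@](O[Si](CC)(CC)CC)(C(C)C)[C@H]12 | intermediate
25 | (1R,3aS,4S,8S,8aS)-8-(tert-butyldimethylsilyloxy)-3a,6-dimethyl-1-(propan-2-yl)-1-(triethylsilyloxy)-1,2,3,3a,4,7,8,8a-octahydroazulen-4-ol (10β-alcohol) | CC(C)(C)[Si](C)(C)O[C@H]1CC(C)=C[C@H](O)[C@@]2(C)CC[C@@](O[Si](CC)(CC)CC)(C(C)C)[C@H]12 | intermediate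
26 | (1R,3aS,4R,8S,8aS)-8-(tert-butyldimethylsilyloxy)-3a,6-dimethyl-1-(propan-2-yl)-1-(triethylsilyloxy)-1,2,3,3a,4,7,8,8a-octahydroazulen-4-yl acetate (10α-acetate) | CC(C)(C)[Si](C)(C)O[C@H]1CC(C)=C[C@@H](OC(C)=O)[C@@]2(C)CC[C@@](O[Si](CC)(CC)CC)(C(C)C)[C@H]12 | intermediate
27 | (1R,3aS,4R,8S,8aS)-1,8-dihydroxy-3a,6-dimethyl-1-(propan-2-yl)-1,2,3,3a,4,7,8,8a-octahydroazulen-4-yl acetate | O[C@H]1CC(C)=C[C@@H](OC(C)=O)[C@@]2(C)CC[C@@](O)(C(C)C)[C@H]12 | intermediate
28 | 4-methoxybenzoyl chloride | COc1ccc(C(Cl)=O)cc1 | starting material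
29 | (1R,3aS,4R,8S,8aS)-4-acetoxy-1-hydroxy-3a,6-dimethyl-1-(propan-2-yl)-1,2,3,3a,4,7,8,8a-octahydroazulen-8-yl 4-methoxybenzoate (CNP0256979.2) | COc1ccc(C(=O)O[C@H]2CC(C)=C[C@@H](OC(C)=O)[C@@]3(C)CC[C@@](O)(C(C)C)[C@H]23)cc1 | target

Total step count: 16. Longest linear sequence: 16 steps (1 → 29).

Steps most likely to fail

Step 12: methylene transfer to the crowded tetrasubstituted enol ether may stall, or the iron oxidation may open the wrong cyclopropane bond or strip the silyl ethers. The fallback keeps the same one-carbon insertion but uses a carbene and a cationic, not radical, opening. It sets out from enol ether 20. Dibromocarbene (CHBr3, KOt-Bu, pentane, −20 °C) should add to the C8=C10 bond to give the gem-dibromocyclopropane F1. On warming in toluene with a little pyridine, F1 should open electrocyclically across the C8–C10 bond with loss of the trimethylsilyl group to give the 9-bromo enone F2. Hydrodebromination (Pd(PPh3)4, Bu3SnH, THF) then returns to the route at enone 24.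

Step 14: displacement at the neopentyl-type allylic C10 may be slow, so that elimination to a diene or allylic transposition competes with inversion. The fallback sets the centre by reagent control instead of inversion and sets out from enone 24. A Corey–Bakshi–Shibata reduction, using the oxazaborolidine antipode that delivers hydride to the β face (catecholborane, toluene, −78 °C), should give the 10α-alcohol F3. Acetylation with retention (Ac2O, DMAP, pyridine) then rejoins the route at acetate 26.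

Step 4: the enolate may add with too little control at the new carbinol carbon C6 (anti versus syn addition). The fallback sets out from aldol 11, taken on as its C6 epimer mixture. Isopropyl addition to the free aldol (i-PrMgCl, LaCl3·2LiCl, chelate-controlled attack on the α face) should give the diol F4 as a C6 epimer mixture. Dess–Martin oxidation of the secondary allylic hydroxyl alone gives the vinyl ketone F5. A Corey–Bakshi–Shibata reduction then fixes C6 by reagent control to give the (6S)-diol F6. Selective silylation of the secondary hydroxyl (TBSOTf, 2,6-lutidine, −78 °C) rejoins the route at alcohol 13.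

Further compounds
F1 | step 12 | gem-dibromocyclopropane: 20 with a CBr2 group (C9) bridging C8 and C10 | CC(C)(C)[Si](C)(C)O[C@H]1CC2(C)C(Br)(Br)C2(O[Si](C)(C)C)[C@@]3(C)CC[C@@](O[Si](CC)(CC)CC)(C(C)C)[C@H]13
F2 | step 12 | (1R,3aS,8S,8aS)-5-bromo-8-(tert-butyldimethylsilyloxy)-3a,6-dimethyl-1-(propan-2-yl)-1-(triethylsilyloxy)-2,3,3a,7,8,8a-hexahydroazulen-4(1H)-one | CC(C)(C)[Si](C)(C)O[C@H]1CC(C)=C(Br)C(=O)[C@@]2(C)CC[C@@](O[Si](CC)(CC)CC)(C(C)C)[C@H]12
F3 | step 14 | (1R,3aS,4R,8S,8aS)-8-(tert-butyldimethylsilyloxy)-3a,6-dimethyl-1-(propan-2-yl)-1-(triethylsilyloxy)-1,2,3,3a,4,7,8,8a-octahydroazulen-4-ol (10α-alcohol) | CC(C)(C)[Si](C)(C)O[C@H]1CC(C)=C[C@@H](O)[C@@]2(C)CC[C@@](O[Si](CC)(CC)CC)(C(C)C)[C@H]12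
F4 | step 4 | (1R,2S,3S)-3-(dimethoxymethyl)-2-(1-hydroxyprop-2-en-1-yl)-3-methyl-1-(propan-2-yl)cyclopentan-1-ol (both C6 epimers) | COC(OC)[C@@]1(C)CC[C@@](O)(C(C)C)[C@@H]1C(O)C=C
F5 | step 4 | 1-[(1R,2R,5S)-5-(dimethoxymethyl)-2-hydroxy-5-methyl-2-(propan-2-yl)cyclopentyl]prop-2-en-1-one | COC(OC)[C@@]1(C)CC[C@@](O)(C(C)C)[C@@H]1C(=O)C=C
F6 | step 4 | (1R,2S,3S)-3-(dimethoxymethyl)-2-[(1S)-1-hydroxyprop-2-en-1-yl]-3-methyl-1-(propan-2-yl)cyclopentan-1-ol | COC(OC)[C@@]1(C)CC[C@@](O)(C(C)C)[C@@H]1[C@@H](O)C=C
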